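The runs are calculated with constants of no real substance; scatter was added.

The pitfall in a sigmoidal flask is to read the first slope as an initial velocity of the catalyst: a slope taken at two percent conversion need not belong to the catalyst, since product may already be at work there.

| setting | zeta | theta | gamma | beta |
|---|---|---|---|---|
| starting material | 100 mM | 150 mM | 100 mM | 50.0 mM |
| catalyst | 3.00 mM | 3.00 mM | 3.00 mM | 1.50 mM |
| product |  |  | 30.0 mM |  |
| time |  |  |  | 130 s |

- zeta run (time / s: [product] / mM): 5.2: 0.3; 12: 0.9; 26: 1.7; 58: 7.0; 130: 49.7
- theta run (time / s: [product] / mM): 5.2: 0.3; 12: 0.7; 26: 3.4; 58: 17.7; 130: 125.1
- gamma run (time / s: [product] / mM): 5.2: 36.0; 12: 43.2; 26: 63.0; 58: 102.5; 130: 128.1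

(each reading ± 0.3 mM)

* the power of [starting material] that the first rate follows, about the charge of the zeta run; measure it at two percent of starting material made into product (one fixed amount of product, the same in the runs compared)
* product in the beta run at 130 s, as a share of the starting material charged

- Overall: starting material -> product, with catalyst as catalyst.
- Constant volume, constant temperature.
- A reading of a species includes what of it is bound.
- An order is taken over about fifteen percent of the charge, up and down.

The curve can be solved at both ends and joined. At the late end, the gamma run starts with 30.0 mM of product, and the ratio of [product] to the remaining [starting material], taken as exponential, climbs at a mean of 0.0431 s⁻¹ between 5.2 s and 58 s. Taking that growth as proportional to the total of starting material and product, the zeta run multiplies its product at 0.0332 s⁻¹, pseudo-first-order in product while [starting material] stays near its charge.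

But the zeta run began without product and still shows 0.3 mM at 5.2 s, so the early end needs a second term. The rate is therefore written as the growth constant over that total, times [starting material], times the sum of [product] and a head start. The zeta reading of 7.0 mM at 58 s gives 1.31 mM for the head start, the [product] at which the path through product runs as fast as the path through catalyst.

One objection is that the head start may shift with [starting material]. The theta reading at the same time gives 1.20 mM, against 1.31 mM from the zeta run. At 2.00 mM of product, the two runs then give an order of 0.935, though across a wider span than the one asked.

The harder objection concerns the beta run, where catalyst stands at 1.50 mM against 3.00 mM in the zeta run. Here the growth is kept free of catalyst, which gives a factor of 8.63 over 130 s. If the head start follows catalyst to the first power, it becomes 0.653 mM and the yield 8.95%. If it follows the square, the yield is 4.71%. The reckoning here commits to the first.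

The forecast, noting that “no run varied the catalyst”, takes the whole rate as proportional to catalyst instead and gives an order of 1 and a beta yield of 4.5%, a different yield from the one reckoned here.

The simulation gives an order of 0.94 and a beta yield of 7.41%, both forecast values standing within their margins, from these steps:

    catalyst + starting material ⇌ catalyst-substrate complex, settled at all times (2.790 M⁻¹)
    catalyst-substrate complex + catalyst → product + 2 catalyst (70.60 M⁻¹ s⁻¹)
    2 catalyst ⇌ resting dimer, settled at all times (243.0 M⁻¹)
    starting material + product → 2 product (0.3290 M⁻¹ s⁻¹)

Early in the zeta run, the apparent order in catalyst is 0.59. The beta yield is higher than 4.71% and lower than 8.95%. Run backwards through the same growth factor, it asks for a head start of 0.530 mM, which is 0.405 of the zeta value. In the gamma run, with 2.00 mM made, the head start predicts a rate 10.1 times that of the zeta run, and the simulated ratio is 10.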